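The route rests on cutting ring A at C5–C6, C7–C8 and C4a–C5. Ring A is a fully substituted phloroglucinol (oxygen on C5, C7 and C8a, prenyl on C6 and C8, the C4 carbonyl on C4a). The key step exploits exactly this pattern by building the ring from a ketene and a siloxyalkyne, so each substituent is placed by connectivity and no phenol is ever prenylated. In one operation a photochemical Wolff rearrangement and benzannulation fuses ring A onto a preformed ring C. The precursor is a (2S)-2-aryl-2,3-dihydropyran-4-one bearing a prenyl-substituted α-diazoketone at C6, paired with a prenyl triisopropylsiloxyalkyne; C2 comes from an asymmetric formal hetero-Diels–Alder reaction.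

Key step: step 11

Remark on the chemistry: prenyl = 3-methylbut-2-en-1-yl; the stereocentre is (2S) throughout because the CIP order at C2 (O1 > aryl carbon > C3) never changes. The B-ring phenol is carried as a triisopropylsilyl ether, the same group the alkyne delivers to O7, so one buffered fluoride treatment ends the synthesis.

Step 1
Reactants: 1 4-hydroxybenzaldehyde; 2 1-bromo-3-methylbut-2-ene (prenyl bromide)
Product: 3 4-hydroxy-3-prenylbenzaldehyde
Conditions: KOH (10% aq.), 0 °C → rt
Reagents that add atoms: none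
Why: ortho-C-alkylation of the phenoxide in water (phenolate C-prenylation) is favoured because hydrogen bonding shields the oxygen and the para position is blocked, so 3 should be obtained after separation from the O-prenyl ether.

Step 2
Reactants: 3 4-hydroxy-3-prenylbenzaldehyde
Product: 4 3-prenyl-4-(triisopropylsilyloxy)benzaldehyde
Conditions: i-Pr3SiCl, imidazole, DMF, rt
Reagents that add atoms: triisopropylsilyl chloride, CC(C)[Si](Cl)(C(C)C)C(C)C
Why: imidazole-promoted silyl ether formation is routine for phenols, and the triisopropylsilyl aryl ether is chosen because it should withstand the tin hydroxide, amide base and organozinc used later.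

Step 3
Reactants: 5 methyl 2,4-dioxopentanoate
Product: 6 methyl (2Z)-2,4-bis(trimethylsilyloxy)penta-2,4-dienoate (moisture sensitive, used directly; the enol ether geometry is lost later)
Conditions: Me3SiOTf (2.2 equiv), Et3N (2.5 equiv), Et2O, 0 °C → rt
Reagents that add atoms: trimethylsilyl trifluoromethanesulfonate, C[Si](C)(C)OS(=O)(=O)C(F)(F)F
Why: soft enolisation with O-silylation (silyl enol ether formation) traps the predominant C2 enol and then turns the methyl ketone into the terminal 2-siloxydiene, the way Danishefsky-type and 1,3-bis(silyloxy) dienes are made.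

Step 4
Reactants: 4 3-prenyl-4-(triisopropylsilyloxy)benzaldehyde; 6 methyl (2Z)-2,4-bis(trimethylsilyloxy)penta-2,4-dienoate
Product: 8 methyl (2S)-4-oxo-2-[3-prenyl-4-(triisopropylsilyloxy)phenyl]-3,4-dihydro-2H-pyran-6-carboxylate, via Mukaiyama aldol adduct 7 (not isolated)
Conditions: (S)-BINOL (20 mol %), Ti(OiPr)4 (20 mol %), 4 Å molecular sieves, THF, −78 → −20 °C; then CF3CO2H (cat.), CH2Cl2, 0 °C
Reagents that add atoms: none
Why: this is a titanium–BINOL-catalysed vinylogous Mukaiyama aldol addition followed by acid cyclocondensation (formal hetero-Diels–Alder reaction), in which the terminal CH2 of the diene is expected to attack the Si face of the titanium-bound aldehyde with (S)-BINOL and so set C2 as S (the antipodal ligand is used should the sense prove opposite), after which acid closes O1–C6 and expels silanol.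

Step 5
Reactants: 8 methyl (2S)-4-oxo-2-[3-prenyl-4-(triisopropylsilyloxy)phenyl]-3,4-dihydro-2H-pyran-6-carboxylate
Product: 10 (2S)-4-oxo-2-[3-prenyl-4-(triisopropylsilyloxy)phenyl]-3,4-dihydro-2H-pyran-6-carboxylic acid, via trimethylstannyl ester 9 (not isolated)
Conditions: Me3SnOH, ClCH2CH2Cl, 70 °C; then 5% aq. HCl wash
Reagents that add atoms: trimethyltin hydroxide, C[Sn](C)(C)O
Why: trimethyltin hydroxide ester hydrolysis cleaves the activated methyl ester under nearly neutral conditions, so C3 is not deprotonated and retro-oxa-Michael opening of the C2–O1 bond, which would erode the stereocentre, is avoided.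

Step 6
Reactants: 11 5-bromo-2-methylpent-2-ene
Product: 12 (4-methylpent-3-en-1-yl)zinc bromide (titrated THF solution, LiCl complex)
Conditions: Zn dust (activated with BrCH2CH2Br and Me3SiCl), LiCl, THF, 50 °C
Reagents that add atoms: zinc, [Zn]
Why: LiCl-assisted direct zinc insertion into a primary alkyl bromide gives an alkylzinc halide mild enough to leave ketones and enones untouched in the next step.

Step 7
Reactants: 10 (2S)-4-oxo-2-[3-prenyl-4-(triisopropylsilyloxy)phenyl]-3,4-dihydro-2H-pyran-6-carboxylic acid; 12 (4-methylpent-3-en-1-yl)zinc bromide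
Product: 14 (2S)-6-(5-methylhex-4-enoyl)-2-[3-prenyl-4-(triisopropylsilyloxy)phenyl]-2,3-dihydro-4H-pyran-4-one, via acid chloride 13 (not isolated)
Conditions: Me2C=C(Cl)NMe2, CH2Cl2, 0 °C → rt; then 12, Pd(PPh3)4 (5 mol %), THF, 0 °C → rt
Reagents that add atoms: 1-chloro-N,N,2-trimethylprop-1-en-1-amine, CC(C)=C(Cl)N(C)C (chlorine of 13 only)
Why: neutral acid chloride formation with the α-chloroenamine is followed by Negishi acylation (oxidative addition of zerovalent palladium to the C–Cl bond, transmetallation from zinc, reductive elimination), and the alkylzinc halide should add neither to the C4 ketone nor to the enone.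

Step 8
Reactants: 14 (2S)-6-(5-methylhex-4-enoyl)-2-[3-prenyl-4-(triisopropylsilyloxy)phenyl]-2,3-dihydro-4H-pyran-4-one
Product: 16 (2S)-6-(2-diazo-5-methylhex-4-enoyl)-2-[3-prenyl-4-(triisopropylsilyloxy)phenyl]-2,3-dihydro-4H-pyran-4-one, via trifluoroacetyl diketone 15 (not isolated)
Conditions: LiN(SiMe3)2 (1.05 equiv), THF, −78 °C; CF3CO2CH2CF3, −78 °C; 5% aq. HCl; then MsN3, Et3N, H2O (1 equiv), MeCN, rt; neutral work-up
Reagents that add atoms: methanesulfonyl azide, CS(=O)(=O)N=[N+]=[N-] (the diazo nitrogens); 2,2,2-trifluoroethyl trifluoroacetate, O=C(OCC(F)(F)F)C(F)(F)F (trifluoroacetyl group of 15 only)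
Why: in this detrifluoroacetylative diazo transfer (Regitz-type deacylative diazo transfer) the side-chain CH2 next to the electron-poor exocyclic ketone, the most acidic position, is enolised at −78 °C and trifluoroacetylated, and the sulfonyl azide then delivers N2 with loss of the trifluoroacetyl group, without prolonged exposure of the C2–O1 bond to base.

Step 9
Reactants: 17 4-methylpent-3-enoic acid
Product: 18 ethyl 4-methylpent-3-enoate
Conditions: EtI, K2CO3, DMF, rt
Reagents that add atoms: iodoethane, CCI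
Why: carboxylate O-alkylation (SN2 esterification) avoids the strong acid that would lactonise or conjugate this β,γ-unsaturated acid.

Step 10
Reactants: 18 ethyl 4-methylpent-3-enoate
Product: 21 5-methyl-1-(triisopropylsilyloxy)hex-4-en-1-yne, via dibromo enolate 19 (not isolated), via lithium ynolate 20 (not isolated)
Conditions: CH2Br2, lithium 2,2,6,6-tetramethylpiperidide, THF, −78 °C; LiN(SiMe3)2, −78 → −20 °C; n-BuLi, −78 °C → rt; i-Pr3SiCl, −78 °C → rt
Reagents that add atoms: dibromomethane, BrCBr; triisopropylsilyl chloride, CC(C)[Si](Cl)(C(C)C)C(C)C; LiN(SiMe3)2, [Li]N([Si](C)(C)C)[Si](C)(C)C (lithium of 19 and 20 only)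
Why: in the Kowalski ester homologation preformed dibromomethyllithium adds to the ester, enolisation and bromine–lithium exchange give a carbenoid that rearranges to the lithium ynolate, and the bulky silyl chloride silylates it on oxygen to give the siloxyalkyne.

Step 11
Reactants: 16 (2S)-6-(2-diazo-5-methylhex-4-enoyl)-2-[3-prenyl-4-(triisopropylsilyloxy)phenyl]-2,3-dihydro-4H-pyran-4-one; 21 5-methyl-1-(triisopropylsilyloxy)hex-4-en-1-yne
Product: 26 (2S)-5-hydroxy-6,8,3′-triprenyl-7,4′-bis(triisopropylsilyloxy)flavanone, via vinylketene 22 (not isolated), via siloxycyclobutenone 23 (not isolated), via dienylketene 24 (not isolated), via cyclohexadienone 25 (not isolated)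
Conditions: 21 (1.5–2 equiv), hν (blue LEDs, ca. 440 nm), degassed ClCH2CH2Cl, rt; then 80 °C
Reagents that add atoms: none
Why: Proposed new method: light-induced Wolff rearrangement of 16 moves the pyranonyl carbon onto the carbene carbon to give vinylketene 22, which adds siloxyalkyne 21 in a [2+2] cycloaddition to form cyclobutenone 23; on warming, 4π electrocyclic opening gives dienylketene 24, 6π electrocyclisation onto pyranone C5 gives dienone 25, and enolisation gives the phenol. The closest known reaction is the Danheiser benzannulation in its diazoketone (photo-Wolff) variant with siloxyalkynes, which turns simple alkenyl and aryl diazoketones into resorcinol monosilyl ethers; a β-alkoxy enone such as this dihydropyranone has not served as the vinyl partner. Ring A closes by thermal disrotatory 6π electrocyclisation (C5–C4a bond) after the transient four-membered ring has formed by [2+2] cycloaddition (C5–C6 and C7–C8 bonds) and reopened. No stereocentre is created, and C2 is a spectator because the sequence is neutral and never enolises C3. The step needs regioselectivity in the [2+2] event, secured by polarisation (the alkyne carbon β to oxygen bonds to the electrophilic ketene carbonyl carbon, placing OH on C5, prenyl on C6 and the silyloxy group on C7), and it needs the Wolff shift to outrun 1,2-hydrogen migration in the carbene, which direct excitation of the diazo chromophore favours.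

Step 12
Reactants: 26 (2S)-5-hydroxy-6,8,3′-triprenyl-7,4′-bis(triisopropylsilyloxy)flavanone
Product: 27 (2S)-5,7-dihydroxy-2-(4-hydroxy-3-prenylphenyl)-6,8-diprenyl-2,3-dihydro-4H-chromen-4-one
Conditions: Bu4NF, AcOH (1:1), THF, 0 °C → rt
Reagents that add atoms: none
Why: fluoride-mediated desilylation of the two aryl silyl ethers is buffered with acetic acid, so that no phenoxide opens the flavanone to the chalcone (which would racemise C2) and no strong acid cyclises the ortho-prenyl phenols to chromans.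

Compound list
1 | 4-hydroxybenzaldehyde | O=Cc1ccc(O)cc1 | starting material
2 | 1-bromo-3-methylbut-2-ene (prenyl bromide) | CC(C)=CCBr | starting material
3 | 4-hydroxy-3-prenylbenzaldehyde | CC(C)=CCc1cc(C=O)ccc1O | intermediate
4 | 3-prenyl-4-(triisopropylsilyloxy)benzaldehyde | CC(C)=CCc1cc(C=O)ccc1O[Si](C(C)C)(C(C)C)C(C)C | intermediate
5 | methyl 2,4-dioxopentanoate | COC(=O)C(=O)CC(C)=O | starting material
6 | methyl (2Z)-2,4-bis(trimethylsilyloxy)penta-2,4-dienoate | COC(=O)/C(O[Si](C)(C)C)=C/C(=C)O[Si](C)(C)C | intermediate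
7 | methyl (2Z,6S)-4-oxo-6-[3-prenyl-4-(triisopropylsilyloxy)phenyl]-2,6-bis(trimethylsilyloxy)hex-2-enoate (aldol adduct, not isolated) | CC(C)=CCc1cc([C@@H](O[Si](C)(C)C)CC(=O)/C=C(\O[Si](C)(C)C)C(=O)OC)ccc1O[Si](C(C)C)(C(C)C)C(C)C | intermediate
8 | methyl (2S)-4-oxo-2-[3-prenyl-4-(triisopropylsilyloxy)phenyl]-3,4-dihydro-2H-pyran-6-carboxylate | CC(C)=CCc1cc([C@@H]2CC(=O)C=C(O2)C(=O)OC)ccc1O[Si](C(C)C)(C(C)C)C(C)C | intermediate
9 | trimethylstannyl (2S)-4-oxo-2-[3-prenyl-4-(triisopropylsilyloxy)phenyl]-3,4-dihydro-2H-pyran-6-carboxylate (not isolated) | CC(C)=CCc1cc([C@@H]2CC(=O)C=C(O2)C(=O)O[Sn](C)(C)C)ccc1O[Si](C(C)C)(C(C)C)C(C)C | intermediate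
10 | (2S)-4-oxo-2-[3-prenyl-4-(triisopropylsilyloxy)phenyl]-3,4-dihydro-2H-pyran-6-carboxylic acid | CC(C)=CCc1cc([C@@H]2CC(=O)C=C(O2)C(=O)O)ccc1O[Si](C(C)C)(C(C)C)C(C)C | intermediate
11 | 5-bromo-2-methylpent-2-ene | CC(C)=CCCBr | starting material
12 | (4-methylpent-3-en-1-yl)zinc bromide | CC(C)=CCC[Zn]Br | intermediate
13 | (2S)-4-oxo-2-[3-prenyl-4-(triisopropylsilyloxy)phenyl]-3,4-dihydro-2H-pyran-6-carbonyl chloride (not isolated) | CC(C)=CCc1cc([C@@H]2CC(=O)C=C(O2)C(=O)Cl)ccc1O[Si](C(C)C)(C(C)C)C(C)C | intermediate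
14 | (2S)-6-(5-methylhex-4-enoyl)-2-[3-prenyl-4-(triisopropylsilyloxy)phenyl]-2,3-dihydro-4H-pyran-4-one | CC(C)=CCc1cc([C@@H]2CC(=O)C=C(O2)C(=O)CCC=C(C)C)ccc1O[Si](C(C)C)(C(C)C)C(C)C | intermediate
15 | (2S)-6-[5-methyl-2-(trifluoroacetyl)hex-4-enoyl]-2-[3-prenyl-4-(triisopropylsilyloxy)phenyl]-2,3-dihydro-4H-pyran-4-one (drawn as the diketo tautomer, side-chain CH not defined, not isolated) | CC(C)=CCc1cc([C@@H]2CC(=O)C=C(O2)C(=O)C(CC=C(C)C)C(=O)C(F)(F)F)ccc1O[Si](C(C)C)(C(C)C)C(C)C | intermediate
16 | (2S)-6-(2-diazo-5-methylhex-4-enoyl)-2-[3-prenyl-4-(triisopropylsilyloxy)phenyl]-2,3-dihydro-4H-pyran-4-one | CC(C)=CCc1cc([C@@H]2CC(=O)C=C(O2)C(=O)C(=[N+]=[N-])CC=C(C)C)ccc1O[Si](C(C)C)(C(C)C)C(C)C | intermediate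
17 | 4-methylpent-3-enoic acid | CC(C)=CCC(=O)O | starting material
18 | ethyl 4-methylpent-3-enoate | CCOC(=O)CC=C(C)C | intermediate
19 | lithium 1,1-dibromo-5-methylhexa-1,4-dien-2-olate (not isolated) | [Li+].CC(C)=CCC([O-])=C(Br)Br | intermediate
20 | lithium 5-methylhex-4-en-1-yn-1-olate (not isolated) | [Li+].CC(C)=CCC#C[O-] | intermediate
21 | 5-methyl-1-(triisopropylsilyloxy)hex-4-en-1-yne | CC(C)=CCC#CO[Si](C(C)C)(C(C)C)C(C)C | intermediate
22 | vinylketene, 5-methyl-2-{(2S)-4-oxo-2-[3-prenyl-4-(triisopropylsilyloxy)phenyl]-3,4-dihydro-2H-pyran-6-yl}hexa-1,4-dien-1-one (not isolated) | CC(C)=CCc1cc([C@@H]2CC(=O)C=C(O2)C(CC=C(C)C)=C=O)ccc1O[Si](C(C)C)(C(C)C)C(C)C | intermediate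
23 | siloxycyclobutenone, 2,4-diprenyl-3-(triisopropylsilyloxy)-4-{(2S)-4-oxo-2-[3-prenyl-4-(triisopropylsilyloxy)phenyl]-3,4-dihydro-2H-pyran-6-yl}cyclobut-2-en-1-one (ring C4 not defined, not isolated) | CC(C)=CCc1cc([C@@H]2CC(=O)C=C(O2)C3(CC=C(C)C)C(=O)C(CC=C(C)C)=C3O[Si](C(C)C)(C(C)C)C(C)C)ccc1O[Si](C(C)C)(C(C)C)C(C)C | intermediate
24 | dienylketene, 2,4-diprenyl-3-(triisopropylsilyloxy)-4-{(2S)-pyranon-6-yl}buta-1,3-dien-1-one with the pyranonyl and ketenyl groups cis (not isolated) | CC(C)=CCc1cc([C@@H]2CC(=O)C=C(O2)/C(CC=C(C)C)=C(/O[Si](C(C)C)(C(C)C)C(C)C)C(CC=C(C)C)=C=O)ccc1O[Si](C(C)C)(C(C)C)C(C)C | intermediate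
25 | cyclohexadienone, the 4a-H keto tautomer of 26 (C4a not defined, not isolated) | CC(C)=CCc1cc([C@@H]2CC(=O)C3C(=O)C(CC=C(C)C)=C(O[Si](C(C)C)(C(C)C)C(C)C)C(CC=C(C)C)=C3O2)ccc1O[Si](C(C)C)(C(C)C)C(C)C | intermediate
26 | (2S)-5-hydroxy-6,8,3′-triprenyl-7,4′-bis(triisopropylsilyloxy)flavanone | CC(C)=CCc1cc([C@@H]2CC(=O)c3c(O)c(CC=C(C)C)c(O[Si](C(C)C)(C(C)C)C(C)C)c(CC=C(C)C)c3O2)ccc1O[Si](C(C)C)(C(C)C)C(C)C | intermediate
27 | (2S)-5,7-dihydroxy-2-(4-hydroxy-3-prenylphenyl)-6,8-diprenyl-2,3-dihydro-4H-chromen-4-one | CC(C)=CCc1cc([C@@H]2CC(=O)c3c(O)c(CC=C(C)C)c(O)c(CC=C(C)C)c3O2)ccc1O | target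

Total step count: 12. Longest linear sequence: 8 steps (steps 1, 2, 4, 5, 7, 8, 11, 12 from 4-hydroxybenzaldehyde).

Steps most likely to fail

Step 11 (bears the label). After loss of N2 the carbene may undergo 1,2-hydrogen migration from the allylic CH2 to a dienone instead of the Wolff shift. The electron-poor dienylketene may also be consumed before it closes onto C5, so material drains away before ring A forms. The fallback uses known chemistry, sets out from 3 (with 2) and returns at 27.
- 3 is converted with MOMCl and i-Pr2NEt into 4-(methoxymethoxy)-3-prenylbenzaldehyde F1.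
- Commercial 2,4,6-trihydroxyacetophenone is C-prenylated twice with 2 in aqueous KOH to 2,4,6-trihydroxy-3,5-diprenylacetophenone F2; this is the modestly selective prenylation the main route avoids.
- MOMCl and i-Pr2NEt convert F2 into 2-hydroxy-4,6-bis(methoxymethoxy)-3,5-diprenylacetophenone F3, the chelated hydroxyl staying free.
- Claisen–Schmidt condensation of F3 with F1 (KOH, EtOH) should give the (E)-2′-hydroxychalcone F4.
- NaOAc in refluxing EtOH closes F4 by oxa-Michael addition to racemic 5,7,4′-tris(methoxymethoxy)-6,8,3′-triprenylflavanone F5.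
- Asymmetric transfer hydrogenation with RuCl[(R,R)-TsDPEN](p-cymene) and HCO2H/Et3N is stopped near half conversion. It is expected to reduce the (2R)-enantiomer to the (2R,4R)-flavan-4-ol F7 and to leave the (2S)-tris(methoxymethoxy)flavanone F6; the other catalyst antipode is used if the sense is reversed.
- F6 is separated and deprotected with HCl in MeOH to give 27.

Step 4. The ester-bearing diene is less nucleophilic than the parent dienes, so addition to the electron-rich aldehyde may be slow and an uncatalysed silyl-mediated pathway may compete, lowering conversion and facial selectivity. The fallback sets out from 4 and returns at 8.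
- Brown allylation of 4 with B-allyldiisopinocampheylborane derived from (+)-α-pinene (Et2O, −78 °C, ethanolamine work-up) is expected to attack the Si face and give (1S)-1-[3-prenyl-4-(triisopropylsilyloxy)phenyl]but-3-en-1-ol F8.
- Et3SiCl and imidazole give its triethylsilyl ether F9.
- Tsuji–Wacker oxidation (PdCl2, CuCl, O2, DMF/H2O) of the terminal alkene, which leaves the trisubstituted prenyl alkenes alone, gives (4S)-4-[3-prenyl-4-(triisopropylsilyloxy)phenyl]-4-(triethylsilyloxy)butan-2-one F10.
- Kinetic enolisation of the methyl group with LiN(SiMe3)2 at −78 °C and Claisen condensation with dimethyl oxalate give methyl (2Z,6S)-2-hydroxy-4-oxo-6-[3-prenyl-4-(triisopropylsilyloxy)phenyl]-6-(triethylsilyloxy)hex-2-enoate F11.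
- Catalytic CF3CO2H in CH2Cl2 removes the triethylsilyl group and cyclodehydrates F11 to 8.

Step 8. Enolisation may compete at C3, putting the trifluoroacetyl group on the wrong carbon, or base may open the C2–O1 bond by retro-oxa-Michael reaction and erode enantiopurity. The fallback sets out from 11 and 13 and returns at 15 (then 16); it makes the pyranone the electrophile so that only the small partner is enolised.
- 11 is converted with Mg in THF into (4-methylpent-3-en-1-yl)magnesium bromide F12.
- F12 is added to ethyl trifluoroacetate at −78 °C to give 1,1,1-trifluoro-6-methylhept-5-en-2-one F13; the tetrahedral adduct survives until work-up, so addition stops at the ketone.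
- The lithium enolate of F13 (LiN(SiMe3)2, THF, −78 °C, two equivalents) is C-acylated with acid chloride 13 to give 15 directly.
- 15 then undergoes the sulfonyl azide transfer of step 8 to 16.

Further compounds
F1 | step 11 | 4-(methoxymethoxy)-3-prenylbenzaldehyde | CC(C)=CCc1cc(C=O)ccc1OCOC
F2 | step 11 | 2,4,6-trihydroxy-3,5-diprenylacetophenone | CC(=O)c1c(O)c(CC=C(C)C)c(O)c(CC=C(C)C)c1O
F3 | step 11 | 2-hydroxy-4,6-bis(methoxymethoxy)-3,5-diprenylacetophenone | CC(=O)c1c(O)c(CC=C(C)C)c(OCOC)c(CC=C(C)C)c1OCOC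
F4 | step 11 | (E)-1-[2-hydroxy-4,6-bis(methoxymethoxy)-3,5-diprenylphenyl]-3-[4-(methoxymethoxy)-3-prenylphenyl]prop-2-en-1-one | CC(C)=CCc1cc(/C=C/C(=O)c2c(O)c(CC=C(C)C)c(OCOC)c(CC=C(C)C)c2OCOC)ccc1OCOC
F5 | step 11 | racemic 5,7,4′-tris(methoxymethoxy)-6,8,3′-triprenylflavanone | CC(C)=CCc1cc(C2CC(=O)c3c(OCOC)c(CC=C(C)C)c(OCOC)c(CC=C(C)C)c3O2)ccc1OCOC
F6 | step 11 | (2S)-5,7,4′-tris(methoxymethoxy)-6,8,3′-triprenylflavanone | CC(C)=CCc1cc([C@@H]2CC(=O)c3c(OCOC)c(CC=C(C)C)c(OCOC)c(CC=C(C)C)c3O2)ccc1OCOC
F7 | step 11 | (2R,4R)-5,7,4′-tris(methoxymethoxy)-6,8,3′-triprenylflavan-4-ol | CC(C)=CCc1cc([C@H]2C[C@@H](O)c3c(OCOC)c(CC=C(C)C)c(OCOC)c(CC=C(C)C)c3O2)ccc1OCOC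
F8 | step 4 | (1S)-1-[3-prenyl-4-(triisopropylsilyloxy)phenyl]but-3-en-1-ol | CC(C)=CCc1cc([C@@H](O)CC=C)ccc1O[Si](C(C)C)(C(C)C)C(C)C
F9 | step 4 | (1S)-1-[3-prenyl-4-(triisopropylsilyloxy)phenyl]-1-(triethylsilyloxy)but-3-ene | CC(C)=CCc1cc([C@@H](O[Si](CC)(CC)CC)CC=C)ccc1O[Si](C(C)C)(C(C)C)C(C)C
F10 | step 4 | (4S)-4-[3-prenyl-4-(triisopropylsilyloxy)phenyl]-4-(triethylsilyloxy)butan-2-one | CC(C)=CCc1cc([C@@H](O[Si](CC)(CC)CC)CC(C)=O)ccc1O[Si](C(C)C)(C(C)C)C(C)C
F11 | step 4 | methyl (2Z,6S)-2-hydroxy-4-oxo-6-[3-prenyl-4-(triisopropylsilyloxy)phenyl]-6-(triethylsilyloxy)hex-2-enoate | CC(C)=CCc1cc([C@@H](O[Si](CC)(CC)CC)CC(=O)/C=C(\O)C(=O)OC)ccc1O[Si](C(C)C)(C(C)C)C(C)C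
F12 | step 8 | (4-methylpent-3-en-1-yl)magnesium bromide | CC(C)=CCC[Mg]Br
F13 | step 8 | 1,1,1-trifluoro-6-methylhept-5-en-2-one | CC(C)=CCCC(=O)C(F)(F)F
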